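Cuts: first the benzyl–O bond at C3' and the methyl–O bond at C8, which leads back to a flavone-5,8-quinone. Then C4–C4a and O1–C8a together, then C3–C4 (Claisen) and C2–C3 (Grignard) of the side chain.
Enabling feature: on ring A the oxygens at C5 and C8 are para, and C8 lies between the methoxy carbon C7 and C8a, which carries O1. This is the oxygen pattern of 2,6-dimethoxy-1,4-benzoquinone, whose two ring CH carbons (later C4a and C6) are exchanged by its mirror plane, so the first bond may form at either one.
Forward: ring B is bought as 3-hydroxy-4,5-dimethoxybenzaldehyde and after five steps carries the C2–C3–C4 chain plus a sacrificial carboxyl group. Ring A is bought as the quinone, and ring C closes in the step that joins the two halves.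
After the union: quinone to hydroquinone, methylation of the free C8 hydroxyl (the C5 hydroxyl is hydrogen-bonded to C4=O), then hydrogenolysis of the benzyl ether.
Stereochemistry: the target has no stereogenic element, so nothing has to be controlled.

Key step: step 6

Remark: the target is achiral, so the drawn structure is its only stereoisomer. The carbinol centre made in step 2 is racemic and is erased in step 3. The 1,3-dicarbonyl compounds of steps 4 to 6 are drawn as diketo tautomers although they exist largely as chelated enols.

Step 1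
Reactants: 1 3-hydroxy-4,5-dimethoxybenzaldehyde; 2 benzyl bromide
Product: 3 3-(benzyloxy)-4,5-dimethoxybenzaldehyde
Conditions: K2CO3, DMF, rt
Reagents that add atoms: 2 benzyl bromide, BrCc1ccccc1
Why: Williamson ether synthesis, in which the phenol is the only acidic site of 1 and its potassium salt displaces bromide from the benzylic halide by SN2; the ether can later be removed under neutral conditions.

Step 2
Reactants: 3 3-(benzyloxy)-4,5-dimethoxybenzaldehyde
Product: 4 rac-1-[3-(benzyloxy)-4,5-dimethoxyphenyl]ethan-1-ol
Conditions: MeMgBr, THF, 0 °C, then aqueous work-up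
Reagents that add atoms: methylmagnesium bromide, C[Mg]Br
Why: Grignard 1,2-addition to a non-enolisable aromatic aldehyde; the carbinol centre forms as a racemate, which does not matter because step 3 removes it.

Step 3
Reactants: 4 rac-1-[3-(benzyloxy)-4,5-dimethoxyphenyl]ethan-1-ol
Product: 5 1-[3-(benzyloxy)-4,5-dimethoxyphenyl]ethan-1-one
Conditions: activated MnO2, CH2Cl2, rt
Reagents that add atoms: none
Why: MnO2 oxidation of an electron-rich secondary benzylic alcohol, which stops at the ketone and leaves the aryl ethers untouched.

Step 4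
Reactants: 5 1-[3-(benzyloxy)-4,5-dimethoxyphenyl]ethan-1-one; 6 diethyl oxalate
Product: 7 ethyl 4-[3-(benzyloxy)-4,5-dimethoxyphenyl]-2,4-dioxobutanoate
Conditions: NaOEt, EtOH/THF, 0 °C to rt; then 1 M HCl
Reagents that add atoms: 6 diethyl oxalate, CCOC(=O)C(=O)OCC
Why: crossed Claisen condensation, in which the oxalate cannot enolise and is the stronger electrophile, and deprotonation of the 1,3-dicarbonyl product drives the equilibrium, as in the standard route to aryl diketo acids.

Step 5
Reactants: 7 ethyl 4-[3-(benzyloxy)-4,5-dimethoxyphenyl]-2,4-dioxobutanoate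
Product: 8 4-[3-(benzyloxy)-4,5-dimethoxyphenyl]-2,4-dioxobutanoic acid
Conditions: LiOH, THF/H2O, 0 °C to rt; then 1 M HCl to pH 2
Reagents that add atoms: lithium hydroxide, [Li+].[OH-]
Why: ester saponification, in which the substrate reacts as its enolate, so the ketone carbonyls are shielded against retro-Claisen cleavage at or below room temperature, and acidification releases the acid.

Step 6
Reactants: 8 4-[3-(benzyloxy)-4,5-dimethoxyphenyl]-2,4-dioxobutanoic acid; 9 2,6-dimethoxy-1,4-benzoquinone
Product: 11 2-[3-(benzyloxy)-4,5-dimethoxyphenyl]-7-methoxy-4H-chromene-4,5,8-trione, via acylquinone 10 (not isolated)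
Conditions: AgNO3 (0.2 equiv), K2S2O8 (2 equiv), 9 (3 equiv), CH2Cl2/H2O 1:1, 40 °C, 8 added over 2 h; then rt until 10 is consumed
Reagents that add atoms: none
Why: Proposed new method: Ag(II), formed from Ag(I) and persulfate, oxidises the carboxylate of 8, CO2 leaves, and the acyl radical (kept by the chelated enol as a β-hydroxyenoyl σ-radical, whose loss of CO would have to give a vinyl radical) adds to a ring CH carbon of 9, forming C4–C4a and a radical on the neighbouring carbon that is stabilised by its methoxy group and the C8 carbonyl; a second one-electron oxidation and loss of the proton restore the quinone as 10. In 10 the methoxy-bearing carbon C8a is the β-carbon of both the C5 and the C4 carbonyl, so the enol oxygen on C2 adds there in a 6-endo-trig oxa-Michael step and methanol is expelled (vinylic addition–elimination), which forms O1–C8a and closes ring C as a 4-pyranone. The closest known reactions are the Minisci-type silver/persulfate decarboxylative acylation of quinones and protonated heteroarenes with α-keto acids and the exchange of quinone methoxy groups by O- and N-nucleophiles; new here are the enolisable aroylpyruvic acid as acyl radical source and the coupling of both events in one flask. Site selectivity is secured by the substrates, since the two CH positions of 9 are symmetry-equivalent and only the methoxy group ortho to the new acyl group lies within reach of the enol oxygen. What must be enforced from outside is mono- over diacylation, because 11 is more electron-poor than 9 and keeps C6–H, and survival of the benzyl ether; the threefold excess of 9, slow addition of 8, extraction of 11 into the organic layer, the mild temperature and the small excess of persulfate serve both ends. No stereocentre is formed.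

Step 7
Reactants: 11 2-[3-(benzyloxy)-4,5-dimethoxyphenyl]-7-methoxy-4H-chromene-4,5,8-trione
Product: 12 2-[3-(benzyloxy)-4,5-dimethoxyphenyl]-5,8-dihydroxy-7-methoxy-4H-chromen-4-one
Conditions: Na2S2O4, EtOAc/H2O, rt, under Ar
Reagents that add atoms: none
Why: dithionite reduction of a quinone to its hydroquinone, a fast two-electron, two-proton transfer for this electron-poor quinone that spares the pyranone and all aryl ethers.

Step 8
Reactants: 12 2-[3-(benzyloxy)-4,5-dimethoxyphenyl]-5,8-dihydroxy-7-methoxy-4H-chromen-4-one
Product: 13 2-[3-(benzyloxy)-4,5-dimethoxyphenyl]-5-hydroxy-7,8-dimethoxy-4H-chromen-4-one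
Conditions: MeI (1.05 equiv), K2CO3 (1.1 equiv), acetone, 40 °C, under Ar
Reagents that add atoms: iodomethane, CI
Why: Williamson O-methylation under substrate control, because the C5 hydroxyl is held in a six-membered hydrogen bond to the C4 carbonyl and is less acidic and less nucleophilic than the C8 hydroxyl, the basis of the classical partial methylation of 5-hydroxyflavones.

Step 9
Reactants: 13 2-[3-(benzyloxy)-4,5-dimethoxyphenyl]-5-hydroxy-7,8-dimethoxy-4H-chromen-4-one
Product: 14 5,3'-dihydroxy-7,8,4',5'-tetramethoxyflavone
Conditions: H2 (1 atm), 10% Pd/C, EtOAc/MeOH, rt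
Reagents that add atoms: none
Why: catalytic hydrogenolysis of an aryl benzyl ether under neutral conditions, which the methyl ethers, the chelated phenol and the conjugated C2–C3 double bond of a flavone withstand.

Compound list
1 | 3-hydroxy-4,5-dimethoxybenzaldehyde | O=Cc1cc(O)c(OC)c(OC)c1 | starting material
2 | benzyl bromide | BrCc1ccccc1 | starting material
3 | 3-(benzyloxy)-4,5-dimethoxybenzaldehyde | O=Cc1cc(OC)c(OC)c(OCc2ccccc2)c1 | intermediate
4 | rac-1-[3-(benzyloxy)-4,5-dimethoxyphenyl]ethan-1-ol (racemate) | CC(O)c1cc(OC)c(OC)c(OCc2ccccc2)c1 | intermediate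
5 | 1-[3-(benzyloxy)-4,5-dimethoxyphenyl]ethan-1-one | CC(=O)c1cc(OC)c(OC)c(OCc2ccccc2)c1 | intermediate
6 | diethyl oxalate | CCOC(=O)C(=O)OCC | starting material
7 | ethyl 4-[3-(benzyloxy)-4,5-dimethoxyphenyl]-2,4-dioxobutanoate | CCOC(=O)C(=O)CC(=O)c1cc(OC)c(OC)c(OCc2ccccc2)c1 | intermediate
8 | 4-[3-(benzyloxy)-4,5-dimethoxyphenyl]-2,4-dioxobutanoic acid | O=C(O)C(=O)CC(=O)c1cc(OC)c(OC)c(OCc2ccccc2)c1 | intermediate
9 | 2,6-dimethoxy-1,4-benzoquinone | COC1=CC(=O)C=C(OC)C1=O | starting material
10 | 1-[3-(benzyloxy)-4,5-dimethoxyphenyl]-3-(2,4-dimethoxy-3,6-dioxocyclohexa-1,4-dien-1-yl)propane-1,3-dione (2-acyl-3,5-dimethoxy-1,4-benzoquinone, not isolated) | COC1=CC(=O)C(C(=O)CC(=O)c2cc(OC)c(OC)c(OCc3ccccc3)c2)=C(OC)C1=O | intermediate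
11 | 2-[3-(benzyloxy)-4,5-dimethoxyphenyl]-7-methoxy-4H-chromene-4,5,8-trione | COC1=CC(=O)C2=C(OC(=CC2=O)c2cc(OC)c(OC)c(OCc3ccccc3)c2)C1=O | intermediate
12 | 2-[3-(benzyloxy)-4,5-dimethoxyphenyl]-5,8-dihydroxy-7-methoxy-4H-chromen-4-one | COc1cc(O)c2c(=O)cc(-c3cc(OC)c(OC)c(OCc4ccccc4)c3)oc2c1O | intermediate
13 | 2-[3-(benzyloxy)-4,5-dimethoxyphenyl]-5-hydroxy-7,8-dimethoxy-4H-chromen-4-one | COc1cc(O)c2c(=O)cc(-c3cc(OC)c(OC)c(OCc4ccccc4)c3)oc2c1OC | intermediate
14 | 5,3'-dihydroxy-7,8,4',5'-tetramethoxyflavone (achiral) | COc1cc(-c2cc(=O)c3c(O)cc(OC)c(OC)c3o2)cc(O)c1OC | target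

Total step count: 9
Longest linear sequence: 9 steps (1 to 14); 2, 6 and 9 enter as purchased compounds.

Steps most likely to fail

Step 6 (new method).
- What may go wrong:
  - The acyl radical may lose CO through its keto tautomer before the rather electron-rich quinone traps it.
  - Ag(II) and the sulfate radical anion may oxidise the enol, the benzylic C–H or ring B instead of the carboxylate.
  - The radical may attack a quinone oxygen instead of carbon.
  - A second acylation may take place at C6 of the more electron-poor product.
- Fallback: this route uses known chemistry only, sets out from 3 and comes back at 12. Claisen–Schmidt condensation of 3 with commercial 2',6'-dihydroxy-4'-methoxyacetophenone (KOH, EtOH) should give the chalcone (E)-3-[3-(benzyloxy)-4,5-dimethoxyphenyl]-1-(2,6-dihydroxy-4-methoxyphenyl)prop-2-en-1-one F1. The two hydroxyls of that ketone are equivalent, so oxidative cyclisation (cat. I2, DMSO, 120 °C) can lead only to 2-[3-(benzyloxy)-4,5-dimethoxyphenyl]-5-hydroxy-7-methoxy-4H-chromen-4-one F2. Elbs persulfate oxidation (K2S2O8, aq. KOH, pyridine, rt) brings in oxygen para to the C5 phenolate as the potassium flavon-8-yl sulfate F3. Warm dilute HCl hydrolyses this ester to 12, after which steps 8 and 9 follow unchanged.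

Step 8.
- What may go wrong:
  - The hydroquinone monoanion may be re-oxidised to the quinone by traces of air.
  - Alkylation may run on to the C5 hydroxyl.
- Fallback: this route sets out from 12 and comes back at 13, and moves the selectivity from the alkylation to a dealkylation. Excess MeI and K2CO3 in DMF should give the air-stable 2-[3-(benzyloxy)-4,5-dimethoxyphenyl]-5,7,8-trimethoxy-4H-chromen-4-one F4. MgI2 etherate (THF, reflux) then cleaves only the C5 methyl ether, because only that oxygen can chelate magnesium together with the C4 carbonyl. This gives 13.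

Step 5.
- What may go wrong:
  - Hydroxide may attack a ketone carbonyl rather than the ester, so that retro-Claisen cleavage returns the acetophenone and oxalate.
- Fallback: this route sets out from 5 and comes back at 8, and frees the acid by acidolysis instead of by base. Claisen condensation of 5 with di-tert-butyl oxalate (LiHMDS, THF, −78 °C to rt) should give tert-butyl 4-[3-(benzyloxy)-4,5-dimethoxyphenyl]-2,4-dioxobutanoate F5. TFA in CH2Cl2 (0 °C to rt) converts F5 into 8.

Further compounds
F1 | step 6 | (E)-3-[3-(benzyloxy)-4,5-dimethoxyphenyl]-1-(2,6-dihydroxy-4-methoxyphenyl)prop-2-en-1-one | COc1cc(O)c(C(=O)/C=C/c2cc(OC)c(OC)c(OCc3ccccc3)c2)c(O)c1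
F2 | step 6 | 2-[3-(benzyloxy)-4,5-dimethoxyphenyl]-5-hydroxy-7-methoxy-4H-chromen-4-one | COc1cc(O)c2c(=O)cc(-c3cc(OC)c(OC)c(OCc4ccccc4)c3)oc2c1
F3 | step 6 | potassium 2-[3-(benzyloxy)-4,5-dimethoxyphenyl]-5-hydroxy-7-methoxy-4-oxo-4H-chromen-8-yl sulfate | COc1cc(O)c2c(=O)cc(-c3cc(OC)c(OC)c(OCc4ccccc4)c3)oc2c1OS(=O)(=O)[O-].[K+]
F4 | step 8 | 2-[3-(benzyloxy)-4,5-dimethoxyphenyl]-5,7,8-trimethoxy-4H-chromen-4-one | COc1cc(OC)c2c(=O)cc(-c3cc(OC)c(OC)c(OCc4ccccc4)c3)oc2c1OC
F5 | step 5 | tert-butyl 4-[3-(benzyloxy)-4,5-dimethoxyphenyl]-2,4-dioxobutanoate | CC(C)(C)OC(=O)C(=O)CC(=O)c1cc(OC)c(OC)c(OCc2ccccc2)c1
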